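The runs stem from a simulated flask on assumed constants, noise included.

The ratio I watch here is the last target reading of the delta run over that of the epsilon run, each as a share of the starting material charged.

| flask | starting material | partner | free catalyst | time |
|---|---|---|---|---|
| epsilon | 0.300 M | 0.300 M | 0.0300 M |  |
| theta | 0.600 M | 0.300 M | 0.0300 M |  |
| delta | 0.300 M | 0.600 M | 0.0300 M |  |
| zeta | 0.300 M | 1.00 M | 0.0300 M | 38 min |

| run | time / min | [target] / M |
|---|---|---|
| epsilon run | 1.5 | 0.0224 |
| epsilon run | 3.4 | 0.0445 |
| epsilon run | 7.6 | 0.0797 |
| epsilon run | 17 | 0.1136 |
| epsilon run | 38 | 0.1327 |
| theta run | 1.5 | 0.0266 |
| theta run | 3.4 | 0.0549 |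
| theta run | 7.6 | 0.0949 |
| theta run | 17 | 0.1423 |
| theta run | 38 | 0.1698 |
| delta run | 1.5 | 0.0422 |
| delta run | 3.4 | 0.0814 |
| delta run | 7.6 | 0.1280 |
| delta run | 17 | 0.1595 |
| delta run | 38 | 0.1641 |

(scatter of a reading: 9 × 10⁻⁴ M)

1. the exponent of [starting material] in the starting rate at the charge of the epsilon run (at the point where two percent of the starting material have become target) (one fixed amount of target, the same in the runs compared)
2. the exponent of [partner] in the starting rate at the charge of the epsilon run (at the point where two percent of the starting material have become target)
3. target in the zeta run at 38 min, as a share of the starting material charged

- Overall: starting material + partner -> target, with free catalyst as catalyst.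
- Constant volume, constant temperature.
- A reading of a species includes what of it is bound.
- "The second partner" is partner.
- An order is taken over about fifteen percent of the charge, up and down.

I build the flask one process at a time. My first model holds the main step by itself, with starting material as the limiting reagent in the zeta run, and it allows the whole charge. Over the first 1.5 min, the delta run makes close to twice the target of the epsilon run, while the theta run makes 1.19 times as much. Over these doublings I read rough orders of 0.914 in partner and 0.248 in starting material.

But the readings stop short, at 44.2% in the epsilon run and 54.7% in the delta run, so my second step adds a dying catalyst. Between the last two readings, the epsilon run still gains 4.15 times what the delta run gains, so I let partner speed the dying as well as the making. That is the symmetric case: the two clocks keep pace, the final share ignores partner, and the ratio stands at 1.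

The readings give 1.24, so I add a third process, a loss on its own clock. A run that ends sooner gives this loss less time, so I take it as proportional to the reciprocal of partner. Doubling partner then halves the loss, which makes the delta run's remaining loss 10 percentage points. Adding that to its share gives my reckoned ceiling, an estimate from this reciprocal rule of the share left when the loss is reckoned away, 65.2%. At the zeta run's partner the loss is 6.3 points, so I commit to 58.9%.

The forecast gives orders of 0.32 and 0.97 and a share of 55%, which is lower than my figure, holding that “Rate and death then both scale with partner”.

The flask gives 0.32 in starting material, 1.0 in partner and 60.7% for the zeta run, 1.8 points above my reckoning and 4.5 points under my reckoned ceiling.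

    free catalyst + starting material ⇌ catalyst-substrate complex, settled at all times (9.370 L mol⁻¹)
    catalyst-substrate complex + partner → target + free catalyst + by-product (2.550 L mol⁻¹ min⁻¹)
    2 starting material → homo dimer (0.1716 L mol⁻¹ min⁻¹)
    free catalyst + partner → spent catalyst + partner (0.5286 L mol⁻¹ min⁻¹)

The death of free catalyst at the hands of partner is the main thing holding the zeta run down. Simulated without the path from free catalyst + partner to spent catalyst + partner, that run climbs from 60.7% to 85.3%, a gain of 25 points and 63% of what is missing. The zeta run without the path from 2 starting material to homo dimer, with the catalyst death kept, reaches 72.5%, which is 7.3 points above my reckoned ceiling.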